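The route rests on closing the 1,2-dioxane late, at O1–C6. In one operation, divalent mercury makes a C3 hydroperoxide add to the (E)-C5=C6 alkene, which forms the ring, the quaternary peroxy carbon C6 and a C5–Hg bond that is later replaced by hydrogen. The step exploits the 1,3-relationship of the C4 methine and C6 across C5 in the dioxane ring: anti addition through a chair with the C4 methyl equatorial relays the C4 configuration to C6. The precursor is the acyclic C3 geminal bis-hydroperoxide of an (R)-α-methyl, (E)-β,γ-unsaturated methyl ketone that already carries the (R)-methyl-branched tail and its cis-styrene.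

Key step: step 11

Remark: atoms are numbered as in the dioxane of the target (O1, O2, C3 to C6, side chain from C7, styrene C15=C16); (R)-citronellal of high enantiomeric purity, (2R,3R)-2,3-dimethyloxirane and (5-chloropent-1-yn-1-yl)benzene are taken as purchasable.

Step 1
Reactants: 1 (R)-citronellal
Product: 2 (4R)-4,8-dimethylnon-7-en-1-yne
Conditions: dimethyl (1-diazo-2-oxopropyl)phosphonate, K2CO3, MeOH, 0 °C → rt
Reagents that add atoms: dimethyl (1-diazo-2-oxopropyl)phosphonate, COP(=O)(OC)C(=[N+]=[N-])C(C)=O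
Why: Ohira–Bestmann (Seyferth–Gilbert) homologation turns the aldehyde into the terminal alkyne with one added carbon (the later C5) under mild carbonate conditions, and the β-stereocentre (the later C8) cannot enolise and is kept.

Step 2
Reactants: 2 (4R)-4,8-dimethylnon-7-en-1-yne
Product: 4 trimethyl[(4R)-4,8-dimethylnon-7-en-1-yn-1-yl]silane, via lithium acetylide 3 (not isolated)
Conditions: n-BuLi, THF, −78 °C; then Me3SiCl, −78 °C → rt
Reagents that add atoms: chlorotrimethylsilane, C[Si](C)(C)Cl
Why: Deprotonation of the terminal alkyne and C-silylation of the acetylide mask the acidic C–H and shield the triple bond for the ozonolysis and Grignard steps.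

Step 3
Reactants: 4 trimethyl[(4R)-4,8-dimethylnon-7-en-1-yn-1-yl]silane
Product: 6 (4R)-4-methyl-7-(trimethylsilyl)hept-6-yn-1-ol, via ozonide 5 (not isolated)
Conditions: O3, CH2Cl2, −78 °C (Sudan red 7B end point); then NaBH4, MeOH, −78 → 0 °C
Reagents that add atoms: ozone, [O-][O+]=O
Why: Ozonolysis with reductive work-up cleaves the electron-rich trisubstituted alkene much faster than the silylated alkyne reacts, and borohydride reduces the ozonide directly to the primary alcohol.

Step 4
Reactants: 6 (4R)-4-methyl-7-(trimethylsilyl)hept-6-yn-1-ol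
Product: 7 (4R)-4-methyl-7-(trimethylsilyl)hept-6-yn-1-yl 4-methylbenzenesulfonate
Conditions: TsCl, Et3N, DMAP (cat.), CH2Cl2, 0 °C → rt
Reagents that add atoms: 4-methylbenzenesulfonyl chloride, Cc1ccc(cc1)S(=O)(=O)Cl
Why: O-Sulfonylation of the unhindered primary alcohol installs the leaving group for the alkyl–alkyl coupling.

Step 5
Reactants: 8 (5-chloropent-1-yn-1-yl)benzene
Product: 9 [(1Z)-5-chloropent-1-en-1-yl]benzene
Conditions: H2 (1 atm), Pd/CaCO3 poisoned with Pb(OAc)2 (Lindlar), quinoline, hexane, rt, stopped after one equivalent of H2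
Reagents that add atoms: none
Why: Lindlar semi-hydrogenation delivers H2 syn to the aryl alkyne and stops at the (Z)-alkene, the primary alkyl chloride being inert.

Step 6
Reactants: 7 (4R)-4-methyl-7-(trimethylsilyl)hept-6-yn-1-yl 4-methylbenzenesulfonate; 9 [(1Z)-5-chloropent-1-en-1-yl]benzene
Product: 12 (4R,11Z)-4-methyl-12-phenyldodec-11-en-1-yne, via Grignard reagent 10 (not isolated), via silyl enyne 11 (not isolated)
Conditions: 9, Mg, THF, 45 °C; then 7, Li2CuCl4 (5 mol%), THF, −78 → 0 °C; then MeOH, K2CO3, rt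
Reagents that add atoms: none
Why: Copper-catalysed cross-coupling of a primary alkyl Grignard reagent with a primary tosylate forms the C11–C12 bond without touching the silyl alkyne or the cis-styrene, and methanolic carbonate then cleaves the C(sp)–Si bond in the same flask.

Step 7
Reactants: 12 (4R,11Z)-4-methyl-12-phenyldodec-11-en-1-yne
Product: 14 (1E,4R,11Z)-1-iodo-2,4-dimethyl-12-phenyldodeca-1,11-diene, via alkenylalane 13 (not isolated)
Conditions: Al(CH3)3, Cp2ZrCl2 (25 mol%), CH2Cl2, 0 °C → rt; then I2, THF, −30 °C, dark, Na2S2O3 quench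
Reagents that add atoms: trimethylaluminium, C[Al](C)C; iodine, II
Why: Negishi zirconium-catalysed methylalumination adds CH3 and Al syn across the terminal alkyne with the methyl on the internal carbon (the later C6), and iodinolysis of the C–Al bond with retention gives the (E)-iodoalkene, the internal cis-styrene not being carbometalated.

Step 8
Reactants: 14 (1E,4R,11Z)-1-iodo-2,4-dimethyl-12-phenyldodeca-1,11-diene; 15 (2R,3R)-2,3-dimethyloxirane
Product: 17 (2R,3R,4E,7R,14Z)-3,5,7-trimethyl-15-phenylpentadeca-4,14-dien-2-ol, via alkenyllithium 16 (not isolated)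
Conditions: t-BuLi (2.1 equiv), Et2O, −78 °C; then 15 (2 equiv), BF3·OEt2, −78 °C
Reagents that add atoms: none
Why: Iodine–lithium exchange with retention of alkene geometry (far faster at −78 °C than any addition to the styrene) and BF3-assisted SN2 opening of the C2-symmetric trans-epoxide, whose two carbons are equivalent, with inversion at the attacked carbon set the C4 methyl stereocentre as (R) (C3 of 17).

Step 9
Reactants: 17 (2R,3R,4E,7R,14Z)-3,5,7-trimethyl-15-phenylpentadeca-4,14-dien-2-ol
Product: 18 (3R,4E,7R,14Z)-3,5,7-trimethyl-15-phenylpentadeca-4,14-dien-2-one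
Conditions: Dess–Martin periodinane, NaHCO3, CH2Cl2, 0 °C → rt
Reagents that add atoms: none
Why: Dess–Martin oxidation under buffered, non-enolising conditions converts the secondary alcohol into the methyl ketone without epimerising the α-centre or moving the β,γ-alkene into conjugation, and the carbinol centre is meant to be lost.

Step 10
Reactants: 18 (3R,4E,7R,14Z)-3,5,7-trimethyl-15-phenylpentadeca-4,14-dien-2-one
Product: 19 (3R,4E,7R,14Z)-2,2-dihydroperoxy-3,5,7-trimethyl-15-phenylpentadeca-4,14-diene
Conditions: 50% aq. H2O2 (excess), Re2O7 (5 mol%), CH3CN/CH2Cl2, 0 °C → rt, short reaction time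
Reagents that add atoms: hydrogen peroxide, OO
Why: Re2O7-catalysed perhydrolysis of a ketone to the 1,1-dihydroperoxide runs through a peroxycarbenium ion under mild conditions that should spare the α-stereocentre and both alkenes, and C3 stays non-stereogenic.

Step 11
Reactants: 19 (3R,4E,7R,14Z)-2,2-dihydroperoxy-3,5,7-trimethyl-15-phenylpentadeca-4,14-diene; 20 mercury diacetate
Product: 21 acetoxy{(3S,4S,5R,6S)-3-hydroperoxy-3,4,6-trimethyl-6-[(2R,9Z)-2-methyl-10-phenyldec-9-en-1-yl]-1,2-dioxan-5-yl}mercury
Conditions: Hg(OAc)2 (1.05 equiv), CH2Cl2, 0 °C → rt, dark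
Reagents that add atoms: mercury diacetate (20), CC(=O)O[Hg]OC(C)=O
Why: Divalent mercury forms a mercurinium ion on the trisubstituted C5=C6 alkene and a hydroperoxy oxygen on C3 opens it at the tertiary carbon C6 (Markovnikov), which is the known intramolecular peroxymercuration (cycloperoxymercuration) of an unsaturated hydroperoxide. The 1,2-dioxane closes in the 6-endo-trig mode through a chair-like transition state. Anti addition across the (E)-alkene sets C6 and C5 together: C7, trans to C4 on the alkene, ends equatorial, the C6 methyl axial and mercury equatorial on C5 (5R). The face is dictated by C4: allylic 1,3-strain with the C6 methyl holds the C4–H in the alkene plane, so the C4 methyl sits equatorial, avoids a 1,3-diaxial clash with the C6 methyl, and C6 forms as (6S) with C7 cis to the C4 methyl. C3 is set by which of the two diastereotopic hydroperoxy groups attacks, the chair with the remaining OOH axial (anomeric) and the C3 methyl equatorial being preferred, and this centre can still equilibrate at the hemiketal stage. The step needs chemoselectivity over the cis-styrene and regioselectivity for 6-endo over 5-exo closure, secured by the more electron-rich trisubstituted alkene, by intramolecular trapping with only one equivalent of Hg(OAc)2, and by the tertiary character of C6.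

Step 12
Reactants: 21 acetoxy{(3S,4S,5R,6S)-3-hydroperoxy-3,4,6-trimethyl-6-[(2R,9Z)-2-methyl-10-phenyldec-9-en-1-yl]-1,2-dioxan-5-yl}mercury
Product: 22 (3S,4R,6S)-3-hydroperoxy-3,4,6-trimethyl-6-[(2R,9Z)-2-methyl-10-phenyldec-9-en-1-yl]-1,2-dioxane
Conditions: NaBH4 (1.2 equiv) in ice-cold H2O, CH2Cl2, 0 °C, 5 min, argon; then aq. NH4Cl
Reagents that add atoms: none
Why: Reductive demercuration: borohydride converts C–HgOAc into an alkylmercury hydride that loses mercury and passes hydrogen to the C5 radical, while the ring O–O bond should survive because epoxide-forming β-scission is stereoelectronically blocked inside the ring and the lipophilic hydroperoxide stays in the organic phase.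

Step 13
Reactants: 22 (3S,4R,6S)-3-hydroperoxy-3,4,6-trimethyl-6-[(2R,9Z)-2-methyl-10-phenyldec-9-en-1-yl]-1,2-dioxane
Product: 23 (3S,4R,6S)-3,4,6-trimethyl-6-[(2R,9Z)-2-methyl-10-phenyldec-9-en-1-yl]-1,2-dioxan-3-ol (target)
Conditions: PPh3 (1.0 equiv), CH2Cl2, 0 °C
Reagents that add atoms: none
Why: Phosphine deoxygenation of the hydroperoxide, far faster than attack on the hindered ring peroxide, leaves the C3–O bond intact and gives the hemiketal with axial OH (3S), the anomerically favoured epimer to which any C3 isomer can also equilibrate through the open hydroperoxy ketone.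

Compound list
1 | (R)-citronellal, (3R)-3,7-dimethyloct-6-enal | C[C@H](CCC=C(C)C)CC=O | starting material
2 | (4R)-4,8-dimethylnon-7-en-1-yne | C[C@H](CCC=C(C)C)CC#C | intermediate
3 | [(4R)-4,8-dimethylnon-7-en-1-yn-1-yl]lithium | C[C@H](CCC=C(C)C)CC#C[Li] | intermediate (not isolated)
4 | trimethyl[(4R)-4,8-dimethylnon-7-en-1-yn-1-yl]silane | C[C@H](CCC=C(C)C)CC#C[Si](C)(C)C | intermediate
5 | trimethyl[(4R)-6-(5,5-dimethyl-1,2,4-trioxolan-3-yl)-4-methylhex-1-yn-1-yl]silane (ozonide, both epimers at the ring CH) | C[C@H](CCC1OOC(C)(C)O1)CC#C[Si](C)(C)C | intermediate (not isolated)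
6 | (4R)-4-methyl-7-(trimethylsilyl)hept-6-yn-1-ol | C[C@H](CCCO)CC#C[Si](C)(C)C | intermediate
7 | (4R)-4-methyl-7-(trimethylsilyl)hept-6-yn-1-yl 4-methylbenzenesulfonate | C[C@H](CCCOS(=O)(=O)c1ccc(C)cc1)CC#C[Si](C)(C)C | intermediate
8 | (5-chloropent-1-yn-1-yl)benzene | ClCCCC#Cc1ccccc1 | starting material
9 | [(1Z)-5-chloropent-1-en-1-yl]benzene | ClCCC/C=C\c1ccccc1 | intermediate
10 | chloro[(4Z)-5-phenylpent-4-en-1-yl]magnesium | Cl[Mg]CCC/C=C\c1ccccc1 | intermediate (not isolated)
11 | trimethyl[(4R,11Z)-4-methyl-12-phenyldodec-11-en-1-yn-1-yl]silane | C[C@H](CCCCCC/C=C\c1ccccc1)CC#C[Si](C)(C)C | intermediate (not isolated)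
12 | (4R,11Z)-4-methyl-12-phenyldodec-11-en-1-yne | C[C@H](CCCCCC/C=C\c1ccccc1)CC#C | intermediate
13 | dimethyl[(1E,4R,11Z)-2,4-dimethyl-12-phenyldodeca-1,11-dien-1-yl]alumane | C[C@H](CCCCCC/C=C\c1ccccc1)C/C(C)=C/[Al](C)C | intermediate (not isolated)
14 | (1E,4R,11Z)-1-iodo-2,4-dimethyl-12-phenyldodeca-1,11-diene | C[C@H](CCCCCC/C=C\c1ccccc1)C/C(C)=C/I | intermediate
15 | (2R,3R)-2,3-dimethyloxirane (trans-2,3-epoxybutane) | C[C@H]1O[C@@H]1C | starting material
16 | [(1E,4R,11Z)-2,4-dimethyl-12-phenyldodeca-1,11-dien-1-yl]lithium | C[C@H](CCCCCC/C=C\c1ccccc1)C/C(C)=C/[Li] | intermediate (not isolated)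
17 | (2R,3R,4E,7R,14Z)-3,5,7-trimethyl-15-phenylpentadeca-4,14-dien-2-ol | C[C@H](CCCCCC/C=C\c1ccccc1)C/C(C)=C/[C@@H](C)[C@@H](C)O | intermediate
18 | (3R,4E,7R,14Z)-3,5,7-trimethyl-15-phenylpentadeca-4,14-dien-2-one | C[C@H](CCCCCC/C=C\c1ccccc1)C/C(C)=C/[C@@H](C)C(C)=O | intermediate
19 | (3R,4E,7R,14Z)-2,2-dihydroperoxy-3,5,7-trimethyl-15-phenylpentadeca-4,14-diene (C3 geminal bis-hydroperoxide) | C[C@H](CCCCCC/C=C\c1ccccc1)C/C(C)=C/[C@@H](C)C(C)(OO)OO | intermediate
20 | mercury diacetate | CC(=O)O[Hg]OC(C)=O | starting material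
21 | acetoxy{(3S,4S,5R,6S)-3-hydroperoxy-3,4,6-trimethyl-6-[(2R,9Z)-2-methyl-10-phenyldec-9-en-1-yl]-1,2-dioxan-5-yl}mercury | C[C@H](CCCCCC/C=C\c1ccccc1)C[C@@]1(C)[C@H]([Hg]OC(C)=O)[C@@H](C)[C@@](C)(OO)OO1 | intermediate
22 | (3S,4R,6S)-3-hydroperoxy-3,4,6-trimethyl-6-[(2R,9Z)-2-methyl-10-phenyldec-9-en-1-yl]-1,2-dioxane | C[C@H](CCCCCC/C=C\c1ccccc1)C[C@@]1(C)C[C@@H](C)[C@@](C)(OO)OO1 | intermediate
23 | (3S,4R,6S)-3,4,6-trimethyl-6-[(2R,9Z)-2-methyl-10-phenyldec-9-en-1-yl]-1,2-dioxan-3-ol | C[C@H](CCCCCC/C=C\c1ccccc1)C[C@@]1(C)C[C@@H](C)[C@@](C)(O)OO1 | target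

Total step count: 13.
Longest linear sequence: 12 steps (steps 1 to 4 and 6 to 13 from 1; step 5 is a one-step branch).

Steps most likely to fail

Step 11 (key step). What may go wrong: mercuration of the cis-styrene in competition with ring closure, acid-promoted reversal of the oxymercuration, or erosion of facial selectivity if the chair is not followed. Fallback: setting out from 19, the ring is closed with an iodonium electrophile in place of mercury, so that no carbon–metal bond is made and C5 is later cleared by a tin radical chain. N-Iodosuccinimide in CH2Cl2 at 0 °C in the dark should give, by the same anti 6-endo addition, the 5-iodo-3-hydroperoxy-1,2-dioxane F1. PPh3 should then reduce the hydroperoxide to the 5-iodo-1,2-dioxan-3-ol F2. Bu3SnH with Et3B/air in toluene at 0 °C should remove iodine from C5, which comes back to the route at 23.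

Step 10. What may go wrong: acid-induced enolisation toward C4 (epimerisation or migration of the alkene into conjugation), Criegee-type rearrangement of the perhydrate, premature non-stereospecific acid cyclisation onto C6, or epoxidation by rhenium peroxo species formed from Re2O7. Fallback: setting out from 18, the bis-hydroperoxide is not made at all. Anhydrous ethereal H2O2 without acid should add reversibly to the ketone to give the hydroxy hydroperoxide (perhydrate) F3. This is trapped in the same flask by Hg(OAc)2 through the same 6-endo peroxymercuration, giving the 5-(acetoxymercurio)-1,2-dioxan-3-ol F4 directly at the hemiketal oxidation level. Neutral demercuration with Bu3SnH in CH2Cl2 at 0 °C then comes back to the route at 23.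

Step 12. What may go wrong: hydride reduction of the hydroperoxide during demercuration, followed by base-induced opening of the resulting hemiketal and over-reduction of the open keto hydroperoxide, or trapping of the C5 radical by oxygen. Fallback: setting out from 21, the order of the two reductions is inverted and borohydride is avoided. Washing with aqueous NaCl should give the chloromercurial F5. Dimethyl sulfide should reduce its hydroperoxide to the chloromercurio hemiketal F6. Bu3SnH in CH2Cl2 at 0 °C should then cleave the C–Hg bond in a neutral radical chain, coming back to the route at 23.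

Further compounds
F1 | step 11 | (3S,4S,5R,6S)-3-hydroperoxy-5-iodo-3,4,6-trimethyl-6-[(2R,9Z)-2-methyl-10-phenyldec-9-en-1-yl]-1,2-dioxane | C[C@H](CCCCCC/C=C\c1ccccc1)C[C@@]1(C)[C@H](I)[C@@H](C)[C@@](C)(OO)OO1
F2 | step 11 | (3S,4S,5R,6S)-5-iodo-3,4,6-trimethyl-6-[(2R,9Z)-2-methyl-10-phenyldec-9-en-1-yl]-1,2-dioxan-3-ol | C[C@H](CCCCCC/C=C\c1ccccc1)C[C@@]1(C)[C@H](I)[C@@H](C)[C@@](C)(O)OO1
F3 | step 10 | (3R,4E,7R,14Z)-2-hydroperoxy-3,5,7-trimethyl-15-phenylpentadeca-4,14-dien-2-ol (both C2 epimers) | C[C@H](CCCCCC/C=C\c1ccccc1)C/C(C)=C/[C@@H](C)C(C)(O)OO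
F4 | step 10 | acetoxy{(3S,4S,5R,6S)-3-hydroxy-3,4,6-trimethyl-6-[(2R,9Z)-2-methyl-10-phenyldec-9-en-1-yl]-1,2-dioxan-5-yl}mercury | C[C@H](CCCCCC/C=C\c1ccccc1)C[C@@]1(C)[C@H]([Hg]OC(C)=O)[C@@H](C)[C@@](C)(O)OO1
F5 | step 12 | chloro{(3S,4S,5R,6S)-3-hydroperoxy-3,4,6-trimethyl-6-[(2R,9Z)-2-methyl-10-phenyldec-9-en-1-yl]-1,2-dioxan-5-yl}mercury | C[C@H](CCCCCC/C=C\c1ccccc1)C[C@@]1(C)[C@H]([Hg]Cl)[C@@H](C)[C@@](C)(OO)OO1
F6 | step 12 | chloro{(3S,4S,5R,6S)-3-hydroxy-3,4,6-trimethyl-6-[(2R,9Z)-2-methyl-10-phenyldec-9-en-1-yl]-1,2-dioxan-5-yl}mercury | C[C@H](CCCCCC/C=C\c1ccccc1)C[C@@]1(C)[C@H]([Hg]Cl)[C@@H](C)[C@@](C)(O)OO1
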